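Start with the easy step: read the last row of each run below, at 4.2 h, and leave the rest aside.

| flask | starting material | free catalyst | target | time |
|---|---|---|---|---|
| beta | 0.600 M | 0.0120 M |  |  |
| alpha | 0.600 M | 0.0120 M | 0.180 M |  |
| eta | 0.900 M | 0.0120 M |  |  |
| zeta | 0.600 M | 0.0180 M |  |  |
| delta | 1.20 M | 0.0120 M |  | 4.2 h |

- beta run (time / h: [target] / M): 0.17: 0.020; 0.38: 0.042; 0.84: 0.086; 1.9: 0.137; 4.2: 0.171
- alpha run (time / h: [target] / M): 0.17: 0.197; 0.38: 0.215; 0.84: 0.245; 1.9: 0.253; 4.2: 0.261
- eta run (time / h: [target] / M): 0.17: 0.024; 0.38: 0.049; 0.84: 0.104; 1.9: 0.185; 4.2: 0.217
- zeta run (time / h: [target] / M): 0.17: 0.034; 0.38: 0.054; 0.84: 0.112; 1.9: 0.182; 4.2: 0.203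

(each reading ± 0.005 M)

- Overall: starting material -> target, with free catalyst as catalyst.
- Constant volume, constant temperature.
- The analysis sees a species whether free or bound.
- An order is taken over about fifteen percent of the charge, up and down.

- order of the initial rate in [starting material], near the charge of the beta run, the rate being that where two percent of its starting material are target (one fixed amount of target, the same in the runs compared)
- order of the initial rate in [free catalyst], near the charge of the beta run, the rate being that where two percent of its starting material are target
- target in the delta run at 4.2 h, as a share of the starting material charged
- which of these the readings show (nothing beyond the main steps / the substrate pairs with itself / two substrates go astray together / the product kills the catalyst / the product binds the substrate / the catalyst dies by itself)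

The beta run has turned 28.5% of its starting material by then, yet it gains 0.0340 M over its last 2.30 h against 0.020 M in its first 0.17 h, so the slowing in the beta run needs another cause than lost starting material. The alpha run, charged with 0.180 M of target, gains 0.0810 M, less than the 0.171 M of beta.

My working picture is that free catalyst dies on meeting target and makes target on meeting starting material, so that with P the [target] and S the [starting material], death goes as P and turnover as S. Catalyst lost per target made then goes as P/S. Replace the falling S by its mean S_m, the charge minus half of the target made. Summing up to the last row, and counting the charged catalyst C as the amount lost by then, you get a constant: the gain in the square of P, halved, divided by S_m and by C.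

Read it row by row: beta gives 2.37, alpha 2.66, eta 2.48 and zeta 2.30. One standard deviation in the last alpha reading moves the alpha value by about 0.194. The mean of the values read, 2.45, is the catalyst budget B, a measure of product-induced deactivation.

Solved for the delta run, B gives 0.251 M, or 20.9% of the charge. Now check the mean: S in the delta run ends 11.7% below S_m, and P goes as the square root of S_m, so a shift of that size moves the answer by 5.85% of its value.

The forecast differs slightly from my figure. It gives orders of 0.45 (0.3 to 0.62) in starting material and 0.65 (0.45 to 0.85) in catalyst, and 20.5% (18.5% to 23%) for delta. Its verdict is that the product kills the catalyst: “Catalyst death driven by product fits”.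

The simulation gives orders of 0.77 in starting material and 1.0 in free catalyst, 21.4% in the delta run, and the verdict that the product kills the catalyst.

    free catalyst + starting material ⇌ catalyst-substrate complex, settled at all times (0.5740 M⁻¹)
    catalyst-substrate complex → target + free catalyst (35.10 h⁻¹)
    free catalyst + target → spent catalyst + target (7.344 M⁻¹ h⁻¹)

That yield makes the budget of the delta run 2.56; carried to the alpha run, it gives 0.259 M of target at 4.2 h against a reading of 0.261 M. Target in the delta run stays low because free catalyst meets target and passes into spent catalyst: delta holds 21.4% at 4.2 h, and the same run without that passing holds 49.1%.

The numbers in the tables stem from a simulated flask with constants of no real substance, and the scatter is random.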